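The target is cut at the sp2–sp3 bond between the vinylic CH of the (E)-C(CH3)=CH unit of the side chain and the CH2CH2 arm on the quaternary carbon of the cyclohexane ring. In one operation, hydroboration of a vinyl group on that ring carbon and palladium-catalysed B-alkyl Suzuki–Miyaura coupling with a C14 (E)-vinyl iodide unite both halves with the trisubstituted alkene geometry intact. The ring partner carries the enal as a Weinreb amide; its (Z)-tetrasubstituted alkene is fixed earlier by a lactone-tethered ring-closing Horner–Wadsworth–Emmons reaction through the one-carbon arm that later becomes the vinyl group.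

Key step: step 17

Assumption: the phosphoramidite (step 1) and the amino-alcohol ligand (step 16) are taken to induce in the same sense as with cyclohexenone and simple aldehydes; if the sense proved opposite, the antipodal ligand would be used.

**Ring fragment**

Step 1
Reactants: 1 4,4-dimethoxycyclohexa-2,5-dien-1-one; 2 tert-butyl(3-iodopropoxy)dimethylsilane
Product: 4 (5S)-5-[3-(tert-butyldimethylsilyloxy)propyl]-4,4-dimethoxycyclohex-2-en-1-one, via dialkylzinc 3 (not isolated)
Conditions: 2, Et2Zn (excess), CuI (0.3 mol %), neat, 50 °C, volatiles removed in vacuo; then 1, Cu(OTf)2 (2 mol %), (R,S,S)-binaphthol bis(1-phenylethyl)amine phosphoramidite (4 mol %), toluene, −25 °C; then H2O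
Reagents that add atoms: none
Why: Iodine–zinc exchange should give the functionalised dialkylzinc, and copper–phosphoramidite-catalysed asymmetric conjugate addition should desymmetrise the quinone monoketal, the ligand choosing between the enantiotopic enone faces so that the single ring stereocentre is set under catalyst control.

Step 2
Reactants: 4 (5S)-5-[3-(tert-butyldimethylsilyloxy)propyl]-4,4-dimethoxycyclohex-2-en-1-one
Product: 5 (5S)-5-[3-(tert-butyldimethylsilyloxy)propyl]-4,4-dimethoxy-6-methylcyclohex-2-en-1-one (mixture of C-6 epimers)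
Conditions: LDA, THF, −78 °C; MeI, −78 → −20 °C
Reagents that add atoms: iodomethane, CI
Why: The remaining ring alkene blocks one side of the ketone, so kinetic enolate alkylation can only occur at C-6; the configuration of the new methine does not matter because it is planarised again in step 3.

Step 3
Reactants: 5 (5S)-5-[3-(tert-butyldimethylsilyloxy)propyl]-4,4-dimethoxy-6-methylcyclohex-2-en-1-one
Product: 6 (5S,6R)-5-[3-(tert-butyldimethylsilyloxy)propyl]-6-(hydroxymethyl)-4,4-dimethoxy-6-methylcyclohex-2-en-1-one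
Conditions: LDA, THF, −78 → 0 °C; CH2O (gas, from paraformaldehyde), −78 °C; then H2O
Reagents that add atoms: formaldehyde, C=O
Why: Aldol addition of the tetrasubstituted lithium enolate to formaldehyde should occur on the face anti to the neighbouring C-5 side chain, which sets the quaternary carbon with CH2OH trans and CH3 cis to that chain.

Step 4
Reactants: 6 (5S,6R)-5-[3-(tert-butyldimethylsilyloxy)propyl]-6-(hydroxymethyl)-4,4-dimethoxy-6-methylcyclohex-2-en-1-one
Product: 7 (2R,3S)-3-[3-(tert-butyldimethylsilyloxy)propyl]-2-(hydroxymethyl)-4,4-dimethoxy-2-methylcyclohexan-1-one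
Conditions: H2 (1 atm), Pd/C, EtOAc, rt
Reagents that add atoms: none
Why: Heterogeneous hydrogenation should saturate the enone alkene, which has served its purpose as a blocking group, without touching the ketal or the silyl ether.

Step 5
Reactants: 7 (2R,3S)-3-[3-(tert-butyldimethylsilyloxy)propyl]-2-(hydroxymethyl)-4,4-dimethoxy-2-methylcyclohexan-1-one
Product: 8 (1S,2R,3S)-3-[3-(tert-butyldimethylsilyloxy)propyl]-2-(hydroxymethyl)-4,4-dimethoxy-1,2-dimethylcyclohexan-1-ol
Conditions: MeMgBr (4 equiv), CH2Cl2/Et2O, −78 → 0 °C; then H2O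
Reagents that add atoms: methylmagnesium bromide, C[Mg]Br
Why: In this chelation-controlled Grignard addition the magnesium alkoxide of the equatorial CH2O arm holds the carbonyl, and methyl should enter axially on the face anti to the axial α-methyl group, giving the tertiary alcohol with OH cis to the ring methyl and the new methyl cis to the CH2OH arm.

Step 6
Reactants: 8 (1S,2R,3S)-3-[3-(tert-butyldimethylsilyloxy)propyl]-2-(hydroxymethyl)-4,4-dimethoxy-1,2-dimethylcyclohexan-1-ol; 9 2-(diethoxyphosphoryl)propanoic acid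
Product: 10 [(1R,2S,6S)-6-[3-(tert-butyldimethylsilyloxy)propyl]-2-hydroxy-5,5-dimethoxy-1,2-dimethylcyclohexyl]methyl 2-(diethoxyphosphoryl)propanoate
Conditions: DCC, DMAP (cat.), CH2Cl2, 0 °C → rt
Reagents that add atoms: none
Why: Steglich esterification should acylate the primary hydroxyl selectively, since the tertiary alcohol is far too hindered to compete.

Step 7
Reactants: 10 [(1R,2S,6S)-6-[3-(tert-butyldimethylsilyloxy)propyl]-2-hydroxy-5,5-dimethoxy-1,2-dimethylcyclohexyl]methyl 2-(diethoxyphosphoryl)propanoate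
Product: 11 [(1R,2S,6S)-6-[3-(tert-butyldimethylsilyloxy)propyl]-2-hydroxy-1,2-dimethyl-5-oxocyclohexyl]methyl 2-(diethoxyphosphoryl)propanoate
Conditions: PPTS (cat.), THF/H2O, rt
Reagents that add atoms: water, O
Why: Mild acid hydrolysis should cleave the strained dimethyl ketal while the primary silyl ether, the ester and the phosphonate survive.

Step 8
Reactants: 11 [(1R,2S,6S)-6-[3-(tert-butyldimethylsilyloxy)propyl]-2-hydroxy-1,2-dimethyl-5-oxocyclohexyl]methyl 2-(diethoxyphosphoryl)propanoate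
Product: 12 (1R,9S,10R)-10-[3-(tert-butyldimethylsilyloxy)propyl]-9-hydroxy-1,5,9-trimethyl-3-oxabicyclo[4.3.1]dec-5-en-4-one
Conditions: NaH (1.05 equiv), THF (0.005 M), 0 → 60 °C
Reagents that add atoms: none
Why: In this intramolecular Horner–Wadsworth–Emmons olefination the tether allows closure only to the seven-membered lactone, in which the ester carbonyl and the ring carbon bearing the silyloxypropyl chain are necessarily cis on the new tetrasubstituted alkene, so the (Z) geometry of the future enal is fixed by the ring.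

Step 9
Reactants: 12 (1R,9S,10R)-10-[3-(tert-butyldimethylsilyloxy)propyl]-9-hydroxy-1,5,9-trimethyl-3-oxabicyclo[4.3.1]dec-5-en-4-one
Product: 13 (1R,9S,10R)-10-[3-(tert-butyldimethylsilyloxy)propyl]-1,5,9-trimethyl-9-(triethylsilyloxy)-3-oxabicyclo[4.3.1]dec-5-en-4-one
Conditions: TESOTf, 2,6-lutidine, CH2Cl2, −78 → 0 °C
Reagents that add atoms: triethylsilyl trifluoromethanesulfonate, CC[Si](CC)(CC)OS(=O)(=O)C(F)(F)F
Why: Silylation with a silyl triflate should cap the hindered tertiary alcohol, which removes the retro-aldol pathway of the β-hydroxy aldehyde made in step 11.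

Step 10
Reactants: 13 (1R,9S,10R)-10-[3-(tert-butyldimethylsilyloxy)propyl]-1,5,9-trimethyl-9-(triethylsilyloxy)-3-oxabicyclo[4.3.1]dec-5-en-4-one
Product: 14 (2Z)-2-[(2R,3R,4S)-2-[3-(tert-butyldimethylsilyloxy)propyl]-3-(hydroxymethyl)-3,4-dimethyl-4-(triethylsilyloxy)cyclohexylidene]-N-methoxy-N-methylpropanamide
Conditions: MeNH(OMe)·HCl, AlMe3, CH2Cl2, 0 °C → rt; then aq. sodium potassium tartrate
Reagents that add atoms: N,O-dimethylhydroxylamine hydrochloride, CNOC.Cl
Why: Weinreb aminolysis with the aluminium amide should open the strained bridged lactone irreversibly, freeing the primary alcohol and storing the enal carbon as an amide with the alkene geometry untouched.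

Step 11
Reactants: 14 (2Z)-2-[(2R,3R,4S)-2-[3-(tert-butyldimethylsilyloxy)propyl]-3-(hydroxymethyl)-3,4-dimethyl-4-(triethylsilyloxy)cyclohexylidene]-N-methoxy-N-methylpropanamide
Product: 15 (2Z)-2-[(2R,3S,4S)-2-[3-(tert-butyldimethylsilyloxy)propyl]-3-formyl-3,4-dimethyl-4-(triethylsilyloxy)cyclohexylidene]-N-methoxy-N-methylpropanamide
Conditions: Dess–Martin periodinane, CH2Cl2, 0 °C → rt
Reagents that add atoms: none
Why: Dess–Martin oxidation should give the non-enolisable neopentyl aldehyde without affecting the silyl ethers or the amide.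

Step 12
Reactants: 15 (2Z)-2-[(2R,3S,4S)-2-[3-(tert-butyldimethylsilyloxy)propyl]-3-formyl-3,4-dimethyl-4-(triethylsilyloxy)cyclohexylidene]-N-methoxy-N-methylpropanamide
Product: 16 (2Z)-2-[(2R,3S,4S)-2-[3-(tert-butyldimethylsilyloxy)propyl]-3-ethenyl-3,4-dimethyl-4-(triethylsilyloxy)cyclohexylidene]-N-methoxy-N-methylpropanamide
Conditions: Ph3PCH3Br, KHMDS, THF, 0 °C → rt
Reagents that add atoms: methyltriphenylphosphonium bromide, C[P+](c1ccccc1)(c1ccccc1)c1ccccc1.[Br-]
Why: Wittig methylenation with the small unstabilised ylide should convert even this hindered aldehyde into the vinyl group, and the Weinreb amide is inert to the ylide.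

**Side-chain fragment**

Step 13
Reactants: 17 prop-2-yn-1-ol
Product: 19 (2E)-3-iodo-2-methylprop-2-en-1-ol, via alkenylalane 18 (not isolated)
Conditions: AlMe3 (3 equiv), Cp2ZrCl2 (0.25 equiv), CH2Cl2, 0 °C → rt; then I2, THF, −30 → 0 °C; then H2O
Reagents that add atoms: trimethylaluminium, C[Al](C)C; iodine, II
Why: Negishi zirconium-catalysed carboalumination adds methyl and aluminium syn across the alkyne with aluminium at the terminus, and iododealumination with retention should give the (E)-vinyl iodide.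

Step 14
Reactants: 19 (2E)-3-iodo-2-methylprop-2-en-1-ol
Product: 20 (2E)-3-iodo-2-methylprop-2-enal
Conditions: MnO2, CH2Cl2, rt
Reagents that add atoms: none
Why: Allylic oxidation with MnO2 should give the enal without isomerising the alkene.

Step 15
Reactants: 21 (S)-citronellal [(3S)-3,7-dimethyloct-6-enal]
Product: 23 (3S)-3,7-dimethyloct-6-en-1-yne, via enol nonaflate 22 (not isolated)
Conditions: C4F9SO2F (nonafluorobutanesulfonyl fluoride), P2-Et phosphazene base (2.2 equiv), DMF, −30 °C → rt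
Reagents that add atoms: none
Why: Enol sulfonate formation followed by base-induced elimination should turn CH2–CHO into C≡CH without changing the carbon count, and the stereocentre, being β to the carbonyl, is not enolisable.

Step 16
Reactants: 23 (3S)-3,7-dimethyloct-6-en-1-yne; 20 (2E)-3-iodo-2-methylprop-2-enal
Product: 26 (1E,3S,4E,6S)-1-iodo-2,6,10-trimethylundeca-1,4,9-trien-3-ol, via alkenylborane 24 (not isolated), via alkenylzinc 25 (not isolated)
Conditions: Cy2BH, toluene, 0 °C → rt; Me2Zn, −78 °C; (−)-3-exo-morpholinoisoborneol (5 mol %), 20, −20 → 0 °C; then H2O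
Reagents that add atoms: none
Why: Syn hydroboration of the terminal alkyne (the trisubstituted alkene is too hindered for Cy2BH) gives the (E)-alkenylborane, boron-to-zinc transmetalation gives the alkenylzinc, and the amino-alcohol-catalysed addition should occur on the Si face of the aldehyde to set the (S)-carbinol under catalyst control.

**Coupling and completion**

Step 17
Reactants: 16 (2Z)-2-[(2R,3S,4S)-2-[3-(tert-butyldimethylsilyloxy)propyl]-3-ethenyl-3,4-dimethyl-4-(triethylsilyloxy)cyclohexylidene]-N-methoxy-N-methylpropanamide; 26 (1E,3S,4E,6S)-1-iodo-2,6,10-trimethylundeca-1,4,9-trien-3-ol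
Product: 28 (2Z)-2-[(2R,3S,4S)-2-[3-(tert-butyldimethylsilyloxy)propyl]-3-[(3E,5S,6E,8S)-5-hydroxy-4,8,12-trimethyltrideca-3,6,11-trien-1-yl]-3,4-dimethyl-4-(triethylsilyloxy)cyclohexylidene]-N-methoxy-N-methylpropanamide, via B-alkyl-9-BBN borane 27 (not isolated)
Conditions: 9-BBN dimer, THF, rt → 45 °C; then H2O, 26, Pd(dppf)Cl2 (10 mol %), AsPh3 (10 mol %), Cs2CO3, DMF, rt
Reagents that add atoms: none
Why: 9-BBN should add to the monosubstituted vinyl group with boron at the terminal carbon; zerovalent palladium then inserts into the C–I bond of 26, base-assisted boron-to-palladium transfer of the primary alkyl group follows, and reductive elimination forms the CH2–CH(sp2) bond. The closest known reaction type is the B-alkyl Suzuki–Miyaura coupling of a 9-BBN adduct with an (E)-alkenyl iodide. No ring is closed and no stereocentre is created; the (E) geometry of the trisubstituted alkene is carried over from the vinyl iodide (set by syn carboalumination) because oxidative addition and reductive elimination proceed with retention. The step needs chemoselective hydroboration, secured because the only other C=C of 16 is tetrasubstituted and amide-conjugated and the amide is hindered, and it needs transmetalation to outrun β-hydride elimination, which the wide-bite-angle dppf ligand together with AsPh3 favours. The free allylic alcohol of 26 and both silyl ethers should be inert to the aqueous carbonate conditions.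

Step 18
Reactants: 28 (2Z)-2-[(2R,3S,4S)-2-[3-(tert-butyldimethylsilyloxy)propyl]-3-[(3E,5S,6E,8S)-5-hydroxy-4,8,12-trimethyltrideca-3,6,11-trien-1-yl]-3,4-dimethyl-4-(triethylsilyloxy)cyclohexylidene]-N-methoxy-N-methylpropanamide
Product: 29 (2Z)-2-[(2R,3S,4S)-2-[3-(tert-butyldimethylsilyloxy)propyl]-3-[(3E,5S,6E,8S)-5-hydroxy-4,8,12-trimethyltrideca-3,6,11-trien-1-yl]-3,4-dimethyl-4-(triethylsilyloxy)cyclohexylidene]propanal
Conditions: DIBAL (4 equiv), THF, −78 °C; then aq. sodium potassium tartrate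
Reagents that add atoms: none
Why: Weinreb amide reduction stops at the chelated tetrahedral aluminate, so the (Z)-enal should be released only on work-up, with no oxidation step needed in the presence of the free bis-allylic alcohol.

Step 19
Reactants: 29 (2Z)-2-[(2R,3S,4S)-2-[3-(tert-butyldimethylsilyloxy)propyl]-3-[(3E,5S,6E,8S)-5-hydroxy-4,8,12-trimethyltrideca-3,6,11-trien-1-yl]-3,4-dimethyl-4-(triethylsilyloxy)cyclohexylidene]propanal
Product: 30 (2Z)-2-[(2R,3S,4S)-4-hydroxy-3-[(3E,5S,6E,8S)-5-hydroxy-4,8,12-trimethyltrideca-3,6,11-trien-1-yl]-2-(3-hydroxypropyl)-3,4-dimethylcyclohexylidene]propanal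
Conditions: TBAF, AcOH, THF, 0 °C → rt
Reagents that add atoms: none
Why: Fluoride desilylation buffered with acetic acid should remove the primary TBS and tertiary TES ethers without deconjugating the enal or ionising the bis-allylic alcohol.

**Compound list**

1 | 4,4-dimethoxycyclohexa-2,5-dien-1-one | COC1(OC)C=CC(=O)C=C1 | starting material
2 | tert-butyl(3-iodopropoxy)dimethylsilane | CC(C)(C)[Si](C)(C)OCCCI | starting material
3 | bis[3-(tert-butyldimethylsilyloxy)propyl]zinc | CC(C)(C)[Si](C)(C)OCCC[Zn]CCCO[Si](C)(C)C(C)(C)C | intermediate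
4 | (5S)-5-[3-(tert-butyldimethylsilyloxy)propyl]-4,4-dimethoxycyclohex-2-en-1-one | C1[C@H](CCCO[Si](C)(C)C(C)(C)C)C(OC)(OC)C=CC1=O | intermediate
5 | (5S)-5-[3-(tert-butyldimethylsilyloxy)propyl]-4,4-dimethoxy-6-methylcyclohex-2-en-1-one (mixture of C-6 epimers) | CC1[C@H](CCCO[Si](C)(C)C(C)(C)C)C(OC)(OC)C=CC1=O | intermediate
6 | (5S,6R)-5-[3-(tert-butyldimethylsilyloxy)propyl]-6-(hydroxymethyl)-4,4-dimethoxy-6-methylcyclohex-2-en-1-one | OC[C@@]1(C)[C@H](CCCO[Si](C)(C)C(C)(C)C)C(OC)(OC)C=CC1=O | intermediate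
7 | (2R,3S)-3-[3-(tert-butyldimethylsilyloxy)propyl]-2-(hydroxymethyl)-4,4-dimethoxy-2-methylcyclohexan-1-one | OC[C@@]1(C)[C@H](CCCO[Si](C)(C)C(C)(C)C)C(OC)(OC)CCC1=O | intermediate
8 | (1S,2R,3S)-3-[3-(tert-butyldimethylsilyloxy)propyl]-2-(hydroxymethyl)-4,4-dimethoxy-1,2-dimethylcyclohexan-1-ol | OC[C@@]1(C)[C@H](CCCO[Si](C)(C)C(C)(C)C)C(OC)(OC)CC[C@]1(C)O | intermediate
9 | 2-(diethoxyphosphoryl)propanoic acid (racemic) | CCOP(=O)(OCC)C(C)C(O)=O | starting material
10 | [(1R,2S,6S)-6-[3-(tert-butyldimethylsilyloxy)propyl]-2-hydroxy-5,5-dimethoxy-1,2-dimethylcyclohexyl]methyl 2-(diethoxyphosphoryl)propanoate | CCOP(=O)(OCC)C(C)C(=O)OC[C@@]1(C)[C@H](CCCO[Si](C)(C)C(C)(C)C)C(OC)(OC)CC[C@]1(C)O | intermediate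
11 | [(1R,2S,6S)-6-[3-(tert-butyldimethylsilyloxy)propyl]-2-hydroxy-1,2-dimethyl-5-oxocyclohexyl]methyl 2-(diethoxyphosphoryl)propanoate | CCOP(=O)(OCC)C(C)C(=O)OC[C@@]1(C)[C@H](CCCO[Si](C)(C)C(C)(C)C)C(=O)CC[C@]1(C)O | intermediate
12 | (1R,9S,10R)-10-[3-(tert-butyldimethylsilyloxy)propyl]-9-hydroxy-1,5,9-trimethyl-3-oxabicyclo[4.3.1]dec-5-en-4-one (bridged seven-membered enoate lactone) | O=C1OC[C@@]2(C)[C@H](CCCO[Si](C)(C)C(C)(C)C)/C(=C1/C)CC[C@]2(C)O | intermediate
13 | (1R,9S,10R)-10-[3-(tert-butyldimethylsilyloxy)propyl]-1,5,9-trimethyl-9-(triethylsilyloxy)-3-oxabicyclo[4.3.1]dec-5-en-4-one | O=C1OC[C@@]2(C)[C@H](CCCO[Si](C)(C)C(C)(C)C)/C(=C1/C)CC[C@]2(C)O[Si](CC)(CC)CC | intermediate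
14 | (2Z)-2-[(2R,3R,4S)-2-[3-(tert-butyldimethylsilyloxy)propyl]-3-(hydroxymethyl)-3,4-dimethyl-4-(triethylsilyloxy)cyclohexylidene]-N-methoxy-N-methylpropanamide | OC[C@@]1(C)[C@H](CCCO[Si](C)(C)C(C)(C)C)/C(=C(/C)C(=O)N(C)OC)CC[C@]1(C)O[Si](CC)(CC)CC | intermediate
15 | (2Z)-2-[(2R,3S,4S)-2-[3-(tert-butyldimethylsilyloxy)propyl]-3-formyl-3,4-dimethyl-4-(triethylsilyloxy)cyclohexylidene]-N-methoxy-N-methylpropanamide | O=C[C@@]1(C)[C@H](CCCO[Si](C)(C)C(C)(C)C)/C(=C(/C)C(=O)N(C)OC)CC[C@]1(C)O[Si](CC)(CC)CC | intermediate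
16 | (2Z)-2-[(2R,3S,4S)-2-[3-(tert-butyldimethylsilyloxy)propyl]-3-ethenyl-3,4-dimethyl-4-(triethylsilyloxy)cyclohexylidene]-N-methoxy-N-methylpropanamide | C=C[C@@]1(C)[C@H](CCCO[Si](C)(C)C(C)(C)C)/C(=C(/C)C(=O)N(C)OC)CC[C@]1(C)O[Si](CC)(CC)CC | intermediate
17 | prop-2-yn-1-ol | OCC#C | starting material
18 | (E)-alkenylalane from methylalumination of 17 (dimethylaluminium alkoxide, dimethylalanyl at the alkene terminus) | C[Al](C)OC/C(C)=C/[Al](C)C | intermediate
19 | (2E)-3-iodo-2-methylprop-2-en-1-ol | OC/C(C)=C/I | intermediate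
20 | (2E)-3-iodo-2-methylprop-2-enal | O=C/C(C)=C/I | intermediate
21 | (S)-citronellal, (3S)-3,7-dimethyloct-6-enal | CC(C)=CCC[C@H](C)CC=O | starting material
22 | (3S)-3,7-dimethylocta-1,6-dien-1-yl nonafluorobutanesulfonate (E/Z mixture) | CC(C)=CCC[C@H](C)C=COS(=O)(=O)C(F)(F)C(F)(F)C(F)(F)C(F)(F)F | intermediate
23 | (3S)-3,7-dimethyloct-6-en-1-yne | CC(C)=CCC[C@H](C)C#C | intermediate
24 | dicyclohexyl[(1E,3S)-3,7-dimethylocta-1,6-dien-1-yl]borane | CC(C)=CCC[C@H](C)/C=C/B(C1CCCCC1)C1CCCCC1 | intermediate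
25 | [(1E,3S)-3,7-dimethylocta-1,6-dien-1-yl](methyl)zinc | CC(C)=CCC[C@H](C)/C=C/[Zn]C | intermediate
26 | (1E,3S,4E,6S)-1-iodo-2,6,10-trimethylundeca-1,4,9-trien-3-ol | CC(C)=CCC[C@H](C)/C=C/[C@H](O)/C(C)=C/I | intermediate
27 | (2Z)-2-[(2R,3S,4S)-3-[2-(9-borabicyclo[3.3.1]nonan-9-yl)ethyl]-2-[3-(tert-butyldimethylsilyloxy)propyl]-3,4-dimethyl-4-(triethylsilyloxy)cyclohexylidene]-N-methoxy-N-methylpropanamide | C(C[C@@]1(C)[C@H](CCCO[Si](C)(C)C(C)(C)C)/C(=C(/C)C(=O)N(C)OC)CC[C@]1(C)O[Si](CC)(CC)CC)B1C2CCCC1CCC2 | intermediate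
28 | (2Z)-2-[(2R,3S,4S)-2-[3-(tert-butyldimethylsilyloxy)propyl]-3-[(3E,5S,6E,8S)-5-hydroxy-4,8,12-trimethyltrideca-3,6,11-trien-1-yl]-3,4-dimethyl-4-(triethylsilyloxy)cyclohexylidene]-N-methoxy-N-methylpropanamide | CC(C)=CCC[C@H](C)/C=C/[C@H](O)/C(C)=C/CC[C@@]1(C)[C@H](CCCO[Si](C)(C)C(C)(C)C)/C(=C(/C)C(=O)N(C)OC)CC[C@]1(C)O[Si](CC)(CC)CC | intermediate
29 | (2Z)-2-[(2R,3S,4S)-2-[3-(tert-butyldimethylsilyloxy)propyl]-3-[(3E,5S,6E,8S)-5-hydroxy-4,8,12-trimethyltrideca-3,6,11-trien-1-yl]-3,4-dimethyl-4-(triethylsilyloxy)cyclohexylidene]propanal | CC(C)=CCC[C@H](C)/C=C/[C@H](O)/C(C)=C/CC[C@@]1(C)[C@H](CCCO[Si](C)(C)C(C)(C)C)/C(=C(/C)C=O)CC[C@]1(C)O[Si](CC)(CC)CC | intermediate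
30 | CNP0323596.2, (2Z)-2-[(2R,3S,4S)-4-hydroxy-3-[(3E,5S,6E,8S)-5-hydroxy-4,8,12-trimethyltrideca-3,6,11-trien-1-yl]-2-(3-hydroxypropyl)-3,4-dimethylcyclohexylidene]propanal | CC(C)=CCC[C@H](C)/C=C/[C@H](O)/C(C)=C/CC[C@@]1(C)[C@H](CCCO)/C(=C(/C)C=O)CC[C@]1(C)O | target

**Count and risks**

Total steps: 19. Longest linear sequence: 15 (steps 1–12, then 17–19); the side chain takes steps 13–16.

The three steps most likely to fail:

1. Step 8. Closure of the seven-membered ring at a hindered ketone may be outrun by intermolecular olefination, and enolisation of the ketone could epimerise the ring carbon bearing the silyloxypropyl chain. The fallback sets out from 8 and returns at 13. Acylation of 8 with 2-bromopropanoyl bromide and pyridine would give the bromo ester F1, and TESOTf/2,6-lutidine would give its tertiary triethylsilyl ether F2. PPTS in THF/H2O would then unmask the ketone F3. SmI2 (THF, −78 °C, high dilution) would close the ring by an intramolecular Reformatsky reaction to the β-hydroxy lactone F4. Dehydration with Martin sulfurane, followed by DBU to bring the alkene into conjugation, would give 13.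

2. Step 17. Hydroboration of the doubly neopentyl vinyl group may be slow enough for 9-BBN to attack the Weinreb amide, and the alkylpalladium intermediate may undergo β-hydride elimination before reductive elimination. The fallback sets out from 16 and returns at 28, replacing the in situ trialkylborane by an isolated tetracoordinate boron partner. Iridium-catalysed hydroboration with pinacolborane ([Ir(cod)Cl]2, dppe, CH2Cl2) would give the pinacol boronate F5 without touching the amide. KHF2 in MeOH/H2O would convert it into the potassium trifluoroborate F6, which can be purified. Coupling of F6 with 26 (Pd(dppf)Cl2, Cs2CO3, THF/H2O, 70 °C) would give 28.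

3. Step 1. Transfer of the functionalised alkyl group from zinc may be slow or poorly face-selective, which would erode the enantiomeric purity of the whole ring fragment. The fallback sets out from 1 and returns at 7. Hayashi–Miyaura addition of (E)-3-(tert-butyldimethylsilyloxy)prop-1-enylboronic acid pinacol ester to 1 (Rh(acac)(C2H4)2, (R)-BINAP, dioxane/H2O) would give the alkenyl adduct F7. LDA/MeI would give the methyl ketone F8, and LDA/CH2O the hydroxymethyl compound F9. Hydrogenation of both C=C bonds (H2, Rh/Al2O3, EtOAc) would give 7.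

Further compounds
F1 | step 8 | [(1R,2S,6S)-6-[3-(tert-butyldimethylsilyloxy)propyl]-2-hydroxy-5,5-dimethoxy-1,2-dimethylcyclohexyl]methyl 2-bromopropanoate | CC(Br)C(=O)OC[C@@]1(C)[C@H](CCCO[Si](C)(C)C(C)(C)C)C(OC)(OC)CC[C@]1(C)O
F2 | step 8 | triethylsilyl ether of F1 at the tertiary hydroxyl | CC(Br)C(=O)OC[C@@]1(C)[C@H](CCCO[Si](C)(C)C(C)(C)C)C(OC)(OC)CC[C@]1(C)O[Si](CC)(CC)CC
F3 | step 8 | [(1R,2S,6S)-6-[3-(tert-butyldimethylsilyloxy)propyl]-1,2-dimethyl-5-oxo-2-(triethylsilyloxy)cyclohexyl]methyl 2-bromopropanoate | CC(Br)C(=O)OC[C@@]1(C)[C@H](CCCO[Si](C)(C)C(C)(C)C)C(=O)CC[C@]1(C)O[Si](CC)(CC)CC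
F4 | step 8 | 10-[3-(tert-butyldimethylsilyloxy)propyl]-6-hydroxy-1,5,9-trimethyl-9-(triethylsilyloxy)-3-oxabicyclo[4.3.1]decan-4-one (β-hydroxy lactone, ring stereocentres as in 13, C-5 and C-6 as formed) | O=C1OC[C@@]2(C)[C@H](CCCO[Si](C)(C)C(C)(C)C)C(O)(C1C)CC[C@]2(C)O[Si](CC)(CC)CC
F5 | step 17 | pinacol boronate of the hydroborated vinyl group of 16 [2-(4,4,5,5-tetramethyl-1,3,2-dioxaborolan-2-yl)ethyl in place of ethenyl] | CC1(C)OB(CC[C@@]2(C)[C@H](CCCO[Si](C)(C)C(C)(C)C)/C(=C(/C)C(=O)N(C)OC)CC[C@]2(C)O[Si](CC)(CC)CC)OC1(C)C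
F6 | step 17 | potassium trifluoroborate corresponding to F5 | [K+].F[B-](F)(F)CC[C@@]1(C)[C@H](CCCO[Si](C)(C)C(C)(C)C)/C(=C(/C)C(=O)N(C)OC)CC[C@]1(C)O[Si](CC)(CC)CC
F7 | step 1 | (5R)-5-[(1E)-3-(tert-butyldimethylsilyloxy)prop-1-en-1-yl]-4,4-dimethoxycyclohex-2-en-1-one | C1[C@H](/C=C/CO[Si](C)(C)C(C)(C)C)C(OC)(OC)C=CC1=O
F8 | step 1 | (5S)-5-[(1E)-3-(tert-butyldimethylsilyloxy)prop-1-en-1-yl]-4,4-dimethoxy-6-methylcyclohex-2-en-1-one (mixture of C-6 epimers) | CC1[C@H](/C=C/CO[Si](C)(C)C(C)(C)C)C(OC)(OC)C=CC1=O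
F9 | step 1 | (5S,6R)-5-[(1E)-3-(tert-butyldimethylsilyloxy)prop-1-en-1-yl]-6-(hydroxymethyl)-4,4-dimethoxy-6-methylcyclohex-2-en-1-one | OC[C@@]1(C)[C@H](/C=C/CO[Si](C)(C)C(C)(C)C)C(OC)(OC)C=CC1=O
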